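**Retrosynthetic overview**

1. Both C15 halves come from 15-pentadecanolide 1: HI opening gives 15-iodopentadecanoic acid 2; half-reduction to 15-hydroxypentadecanal 3 and condensation give its trityl hydrazone 4.
2. Ester C–O disconnection: 2 + 4 give the open-chain ester 5, so the ester is made before the ring.
3. Key disconnection, C15–C16 (mid-chain, opposite the ester): the former aldehyde carbon of 5 is deprotonated to azo anion 6, a masked acyl anion that later sheds N2 instead of being unmasked to C=O. It attacks the iodide-bearing carbon, and diazene 7 collapses to the CH2–CH2 unit of target 8.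
4. Ring order: there is one ring only, the 31-membered lactone, closed last by the C–C bond and not by lactonisation.

Assumption: the SMILES is read as one carbonyl carbon plus 29 CH2 groups in a 31-membered lactone (oxacyclohentriacontan-2-one, C30H58O2); it has no stereocentre, so there is no enantiomer to control, and tritylhydrazine is taken as a bought reagent.

**Route**

Step 1
Reactants: 1 15-pentadecanolide (oxacyclohexadecan-2-one)
Product: 2 15-iodopentadecanoic acid
Conditions: 57% aq. HI (5 equiv), AcOH, 100 °C, 12 h; aq. Na2S2O3 wash
Reagents that add atoms: hydrogen iodide, I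
Why: Acidolytic ring opening of a lactone (SN2 attack of iodide at the primary O-alkyl carbon of the protonated ester, as in the HBr opening of macrolides to ω-bromo acids); it is a net addition of HI across the C–O bond, so the step has no by-product.

Step 2
Reactants: 1 15-pentadecanolide
Product: 4 (E)-15-(2-tritylhydrazinylidene)pentadecan-1-ol, via 15-hydroxypentadecanal 3 (not isolated)
Conditions: i-Bu2AlH (1.05 equiv), CH2Cl2, −78 °C, 1 h; MeOH, then aq. potassium sodium tartrate, rt; dried (MgSO4) organic layer + TrNHNH2 (1.1 equiv), rt, 2 h
Reagents that add atoms: tritylhydrazine, NNC(c1ccccc1)(c1ccccc1)c1ccccc1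
Why: Partial reduction of a lactone with one equivalent of i-Bu2AlH at −78 °C stops at the aldehyde level, and the labile ω-hydroxy aldehyde is trapped at once by hydrazone formation with tritylhydrazine, which installs the N–H needed to reverse the polarity of the former carbonyl carbon; no stereocentre is formed.

Step 3
Reactants: 2 15-iodopentadecanoic acid; 4 (E)-15-(2-tritylhydrazinylidene)pentadecan-1-ol
Product: 5 (E)-15-(2-tritylhydrazinylidene)pentadecyl 15-iodopentadecanoate
Conditions: DCC (1.1 equiv), DMAP (0.1 equiv), CH2Cl2, 0 °C → rt
Reagents that add atoms: none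
Why: Steglich esterification acylates the primary alcohol under neutral conditions, while the hydrazone N–H is shielded by the trityl group and the primary iodide is untouched at room temperature.

Step 4
Reactants: 5 (E)-15-(2-tritylhydrazinylidene)pentadecyl 15-iodopentadecanoate
Product: 8 oxacyclohentriacontan-2-one (30-triacontanolide), via potassium azo anion 6 (not isolated), via macrocyclic trityl diazene 7 (not isolated)
Conditions: KN(SiMe3)2 (1.05 equiv), THF (1 mM in 5), −78 → −20 °C, 6 h; then EtSH (10 equiv), −20 °C → rt
Reagents that add atoms: none
Why: Proposed new method: the hydrazone N–H, more acidic than the ester α-CH2, is removed by KN(SiMe3)2 to give an azo anion whose trityl-shielded nitrogen leaves the former aldehyde carbon as the nucleophilic site, and at 1 mM this carbon closes the strain-free 31-membered ring by SN2 displacement of the primary iodide; the resulting trityl diazene loses N2 and trityl radical on warming and the ring radical takes hydrogen from EtSH to leave CH2–CH2 (the transient stereocentre of 7 is erased); the closest known reaction type is the intermolecular C-alkylation of metalated aldehyde trityl hydrazones (azo anions) by alkyl halides followed by thiol-mediated loss of N2 (reductive alkylation of aldehydes), here run intramolecularly as a macrocyclisation.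

**Compound list**

1 | 15-pentadecanolide (oxacyclohexadecan-2-one) | O=C1CCCCCCCCCCCCCCO1 | starting material
2 | 15-iodopentadecanoic acid | OC(=O)CCCCCCCCCCCCCCI | intermediate
3 | 15-hydroxypentadecanal | O=CCCCCCCCCCCCCCCO | intermediate
4 | (E)-15-(2-tritylhydrazinylidene)pentadecan-1-ol (trityl hydrazone of 3) | OCCCCCCCCCCCCCC/C=N/NC(c1ccccc1)(c1ccccc1)c1ccccc1 | intermediate
5 | (E)-15-(2-tritylhydrazinylidene)pentadecyl 15-iodopentadecanoate | ICCCCCCCCCCCCCCC(=O)OCCCCCCCCCCCCCC/C=N/NC(c1ccccc1)(c1ccccc1)c1ccccc1 | intermediate
6 | potassium azo anion of 5 (5 deprotonated at the hydrazone N–H, potassium salt) | [K+].ICCCCCCCCCCCCCCC(=O)OCCCCCCCCCCCCCC/C=N/[N-]C(c1ccccc1)(c1ccccc1)c1ccccc1 | intermediate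
7 | 17-[(E)-trityldiazenyl]oxacyclohentriacontan-2-one (racemic at C17) | O=C1CCCCCCCCCCCCCCC(/N=N/C(c2ccccc2)(c2ccccc2)c2ccccc2)CCCCCCCCCCCCCCO1 | intermediate
8 | oxacyclohentriacontan-2-one (30-triacontanolide, achiral) | O=C1CCCCCCCCCCCCCCCCCCCCCCCCCCCCCO1 | target

**Step count**

Total step count: 4. Longest linear sequence: 3 steps (1 → 4 → 5 → 8, or 1 → 2 → 5 → 8).

**Steps most likely to fail**

Step 4 is the riskiest. The ring-closing C-alkylation can lose to oligomerisation, to alkylation through the ester enolate, to N-alkylation, or to loss of N2 before the thiol is present. The fallback makes the same polarity-reversed C15–C16 bond between two separate chains and closes the ring at the ester instead. It sets out from 2 and 4. Compound 4 is deprotonated twice with LiN(SiMe3)2 (2.1 equiv, THF, −78 °C) and alkylated at carbon by 2, which has been pre-treated with one equivalent of LiN(SiMe3)2 (THF/DMPU, −78 → −10 °C). This gives the open-chain diazene 30-hydroxy-16-[(E)-trityldiazenyl]triacontanoic acid F1. EtSH (−20 °C → rt) removes N2 and trityl to give 30-hydroxytriacontanoic acid F2. 2,4,6-Trichlorobenzoyl chloride and Et3N (THF, rt) convert F2 into 30-hydroxytriacontanoic 2,4,6-trichlorobenzoic anhydride F3. Slow addition of F3 to DMAP in refluxing toluene (Yamaguchi macrolactonisation) comes back to the route at 8.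

Step 2 is next. i-Bu2AlH may reduce 1 past the aldehyde, or the crude hydroxy aldehyde may oligomerise before it is trapped. The fallback fixes the aldehyde level through an amide and sets out from 1. MeNH(OMe)·HCl and i-PrMgCl (THF, −20 °C) open the lactone to 15-hydroxy-N-methoxy-N-methylpentadecanamide F4. LiAlH4 (1.5 equiv, THF, 0 °C) reduces this Weinreb amide only as far as the aldehyde. The fallback comes back to the route at 3, which is condensed with tritylhydrazine to 4 as in step 2.

Step 3 is third. The hydrazone may be N-acylated or lose trityl during the carbodiimide coupling or on silica. The fallback reverses the order of esterification and hydrazone formation. It sets out from 2 and 3, with 3 used as the dried solution from the reduction stage of step 2. DCC/DMAP (CH2Cl2, 0 °C → rt) gives 15-oxopentadecyl 15-iodopentadecanoate F5. Its aldehyde is then condensed with tritylhydrazine (THF, rt), and the fallback comes back to the route at 5.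

**Further compounds**

F1 | step 4 | 30-hydroxy-16-[(E)-trityldiazenyl]triacontanoic acid (racemic) | OC(=O)CCCCCCCCCCCCCCC(/N=N/C(c1ccccc1)(c1ccccc1)c1ccccc1)CCCCCCCCCCCCCCO
F2 | step 4 | 30-hydroxytriacontanoic acid | OC(=O)CCCCCCCCCCCCCCCCCCCCCCCCCCCCCO
F3 | step 4 | 30-hydroxytriacontanoic 2,4,6-trichlorobenzoic anhydride | O=C(OC(=O)c1c(Cl)cc(Cl)cc1Cl)CCCCCCCCCCCCCCCCCCCCCCCCCCCCCO
F4 | step 2 | 15-hydroxy-N-methoxy-N-methylpentadecanamide | CON(C)C(=O)CCCCCCCCCCCCCCO
F5 | step 3 | 15-oxopentadecyl 15-iodopentadecanoate | ICCCCCCCCCCCCCCC(=O)OCCCCCCCCCCCCCCC=O
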